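At early times the two earlier runs show the first step, so I start there.

| flask | starting material | remark | time |
|---|---|---|---|
| Sunday's | 0.15 M | run made earlier |  |
| Friday's | 0.30 M | run made earlier |  |
| theta | 0.15 M | everything together in a closed stirred flask, run for 12 h | 12 h |
| beta | 0.15 M | one stirred flow tank at steady state, fed with the mixture as stated, mean residence time 12 h |  |

Sunday's run (percent of the starting material charged)

| time / h | intermediate A / % | target / % |
|---|---|---|
| 2.00 | 22 | 1 |
| 4.00 | 31 | 1 |
| 6.00 | 42 | 0 |
| 8.00 | 49 | 0 |
| 10.0 | 53 | 1 |
| 12.0 | 54 | 1 |

Friday's run (percent of the starting material charged)

| time / min | intermediate A / % | target / % |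
|---|---|---|
| 12.0 | 4 | 0 |
| 25.0 | 6 | 0 |
| 40.0 | 7 | 0 |
| 50.0 | 10 | 0 |
| 60.0 | 11 | 0 |
| 80.0 | 15 | 1 |

(standard deviation of a reading: 1.5 percentage points)

1. the set-up with the highest amount of intermediate A at the outlet or at the end, in percent of the starting material put in ("none" if the first two lie within 2 percentage points) (theta / beta / none)
2. amount of intermediate A at the outlet or at the end, in percent of the starting material put in, theta
3. amount of intermediate A at the outlet or at the end, in percent of the starting material put in, beta

- the stated concentrations are those of everything mixed, before any reaction; amounts are the same in each set-up
- the earlier runs were made in a closed, stirred flask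

Friday's run holds 15% of intermediate A after 80.0 min, which gives a first-order constant of 0.122 h⁻¹. Sunday's run, at half the concentration, gives 0.124 h⁻¹ from its first reading, so I take the step as first order.

Sunday's intermediate A nearly stops rising, from 53% to 54% over the last two readings, with target at 1%. Yet by my estimate 23.2% of the starting material remains in Sunday's run at that last reading and still feeds it. If I treat Sunday's curve as turning there, feed equals loss, which gives 0.0523 h⁻¹. That loss means Friday's reading understates what formed, so I put it back: 15.5% formed, and the first constant becomes 0.127 h⁻¹. Going round once more gives the loss constant, the share of intermediate A that disappears per hour, 0.0513 h⁻¹.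

Theta repeats Sunday's run, so I commit to about 54%. For beta, everything in a stirred tank sits at outlet concentration, and a first-order step leaves one over (one plus constant times residence time). My ledger for the starting material, the limiting reagent, therefore reads: 39.7% leaves unreacted, 37.3% leaves as intermediate A, and 23.0% is lost unseen.

The forecast names theta, with 55% for theta and 42% for beta, and says “A reversible step fits well”. My beta figure is lower.

The flask gives theta, with 52.3% in theta and 36.0% in beta.

    starting material → intermediate A (k = 0.122 h⁻¹)
    intermediate A → intermediate B (k = 0.0498 h⁻¹)
    intermediate B → target (k = 0.00761 h⁻¹)
    starting material + intermediate A → side product (k = 0.0451 M⁻¹ h⁻¹)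

In beta, intermediate B stands at 19.7% and target at 1.80%, and the remaining 2.35% of the charge is side product, each of which counts as two, beside my unseen entry of 23.0%. With my two first-order constants, intermediate A late in theta follows the factor 1.68 times the exponential of minus the loss constant times time. For theta left 120 h, that gives 0.356%, and theta holds 0.407%.

All runs were generated by integration for substances that don't exist; noise was put on by code.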